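**Retrosynthetic overview**
1. The route rests on two features of target 18: the erythro pair C2–O1 / C3–O on the dihydrofuran ring (ring B; 2R,3S, trans on the ring), which is C3/C2 of D-ribono-1,4-lactone, and the benzene ring (ring A, C3a–C7a) carrying oxygen at C7a and the side chain para to it at C5.
2. Late stage: both tiglates and the enal lead back to triol 15 and acetyl arene 13 (CBS reduction, desilylation, selective allylic oxidation, acylation).
3. Key disconnection of 13: ring A at C4–C5 and C6–C7 (Diels–Alder addition of but-3-yn-2-one, then dehydrogenation) and ring B at O1–C7a (5-exo-dig hydroalkoxylation), giving acyclic enynol 9.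
4. Enynol 9 comes from 1,4-diketone 6 by twofold methylenation, and 6 from lactone 3 by acetylide addition and hemiketal oxidation; O2 and O3 are told apart at the lactone stage (TBS on O2/O5, TMS on O3), and lactone C1 becomes C3a.
5. Ring order: ring B closes first, ring A second, both in step 7.

Key step: step 7

Remark on the chemistry (assumption): silylation of D-ribono-1,4-lactone is taken to occur at the primary O5 and then at O2, the more acidic hydroxyl α to the carbonyl; the differentiation of O2 from O3 rests on this. TBS = tert-butyldimethylsilyl, TMS = trimethylsilyl.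

**Step 1**
Reactants: 1 D-ribono-1,4-lactone
Product: 2 2,5-di-O-(tert-butyldimethylsilyl)-D-ribono-1,4-lactone
Conditions: TBSCl (2.1 equiv), imidazole, DMF, −20 to 0 °C
Reagents that add atoms: tert-butyldimethylsilyl chloride, CC(C)(C)[Si](C)(C)Cl
Why: Silyl chloride/imidazole silylation takes the primary C5 hydroxyl first and then, of the two secondary hydroxyls, the more acidic C2–OH next to the lactone carbonyl, so the 2,5-bis-silyl ether with free O3 should predominate; no stereocentre is touched.

**Step 2**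
Reactants: 2 2,5-di-O-(tert-butyldimethylsilyl)-D-ribono-1,4-lactone
Product: 3 2,5-di-O-(tert-butyldimethylsilyl)-3-O-(trimethylsilyl)-D-ribono-1,4-lactone
Conditions: TMSCl (1.5 equiv), imidazole, CH2Cl2, 0 °C
Reagents that add atoms: chlorotrimethylsilane, C[Si](C)(C)Cl
Why: Silylation of the remaining hydroxyl as the labile trimethylsilyl ether masks O3 during the carbonyl chemistry and allows its later release under conditions that leave both TBS ethers in place.

**Step 3**
Reactants: 3 2,5-di-O-(tert-butyldimethylsilyl)-3-O-(trimethylsilyl)-D-ribono-1,4-lactone; 4 trimethylsilylacetylene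
Product: 5 2,5-di-O-(tert-butyldimethylsilyl)-3-O-(trimethylsilyl)-1-C-[(trimethylsilyl)ethynyl]-D-ribofuranose (hemiketal as a mixture of anomers)
Conditions: 4, n-BuLi, THF, −78 °C; then 3, −78 °C; AcOH quench at −78 °C
Reagents that add atoms: none
Why: 1,2-Addition of a lithium acetylide to a γ-lactone stops at the lithium hemiketalate at −78 °C, so one alkynyl group is delivered to C1, and the cold acidic quench avoids silyl migration in the ring-opened alkoxide.

**Step 4**
Reactants: 5 the alkynyl hemiketal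
Product: 6 (4R,5S)-4,7-bis(tert-butyldimethylsilyloxy)-1-(trimethylsilyl)-5-(trimethylsilyloxy)hept-1-yne-3,6-dione
Conditions: Dess–Martin periodinane (2.5 equiv), pyridine, CH2Cl2, 0 °C to rt
Reagents that add atoms: none
Why: Dess–Martin oxidation acts on the hydroxy-ynone tautomer in ring–chain equilibrium with the hemiketal (the tertiary anomeric hydroxyl cannot be oxidised), draining the equilibrium to the 1,4-diketone; the C4 stereocentre of ribose is erased on purpose.

**Step 5**
Reactants: 6 the 1,4-diketone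
Product: 7 (3R,4S)-4-(tert-butyldimethylsilyloxy)-2-[(tert-butyldimethylsilyloxy)methyl]-5-methylidene-7-(trimethylsilyl)-3-(trimethylsilyloxy)hept-1-en-6-yne
Conditions: Ph3PCH3Br (4 equiv), KOtBu (3.8 equiv), THF, 0 °C; then 6, −78 to 0 °C
Reagents that add atoms: methyltriphenylphosphonium bromide, C[P+](c1ccccc1)(c1ccccc1)c1ccccc1.[Br-]
Why: Twofold Wittig methylenation converts the ynone carbonyl (1,2-addition) and the dialkyl ketone into 1,1-disubstituted alkenes; low temperature and a slight deficit of base limit enolisation, so both carbinol centres should be retained.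

**Step 6**
Reactants: 7 the bis-silylated dienyne
Product: 9 (3R,4S)-4-(tert-butyldimethylsilyloxy)-2-[(tert-butyldimethylsilyloxy)methyl]-5-methylidenehept-1-en-6-yn-3-ol, via C-desilylated trimethylsilyl ether 8 (not isolated)
Conditions: AgNO3 (10 mol%), CH2Cl2/MeOH/H2O, rt; then PPTS (10 mol%), 0 °C
Reagents that add atoms: none
Why: Silver-catalysed protiodesilylation of the alkynyl C–Si bond followed by mild acid methanolysis of the O–SiMe3 ether are both non-basic, so the secondary TBS group cannot migrate to the freed neighbouring hydroxyl and the much less labile TBS ethers survive.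

**Step 7**
Reactants: 9 the enynol; 10 but-3-yn-2-one
Product: 13 1-[(2R,3S)-3-(tert-butyldimethylsilyloxy)-2-[3-(tert-butyldimethylsilyloxy)prop-1-en-2-yl]-2,3-dihydro-1-benzofuran-5-yl]ethanone, via dimethylideneoxolane diene 11 (not isolated), via tetrahydrobenzofuran cycloadduct 12 (not isolated)
Conditions: Ph3PAuNTf2 (2 mol%), 4 Å MS, toluene, rt; Et3N (5 mol%), then 10 (3 equiv), 60 °C; then DDQ (1.2 equiv), rt
Reagents that add atoms: none
Why: Proposed new method: cationic monovalent gold π-activates the terminal alkyne of 9 and the C3 hydroxyl adds to its inner carbon in a Markovnikov 5-exo-dig oxyauration, protodeauration giving the 2,3-dimethylideneoxolane 11 and with it the O1–C7a bond and ring B. The closest known reactions are gold-catalysed cycloisomerisations of pent-4-yn-1-ols to 2-methylideneoxolanes and Diels–Alder/dehydrogenation sequences of exocyclic 2-alkoxydienes with alkynes; the one-pot union on a 3-methylidene-pent-4-yn-1-ol is new. The s-cis-locked 2-alkoxydiene then adds but-3-yn-2-one in a thermal [4+2] cycloaddition that forms C6–C7 and C4–C5 and closes the six-membered ring as the 4,7-dihydro compound 12, and DDQ removes the two doubly allylic hydrogens to give ring A. No stereocentre is formed; C2 and C3 are C3 and C2 of the ribonolactone and none of their bonds is touched. The step needs O-addition to outrun enyne and 5-endo pathways, which the free hydroxyl placed for 5-exo attack and the silyl group on the neighbouring oxygen secure, and it needs para regiochemistry, which follows from the enol-ether CH2 (future C7, largest HOMO coefficient) bonding to the β-carbon of the ynone so that the acetyl group lands on C5. Over-oxidation to the benzofuran is not expected, because it would require loss of the C3 silyloxy group and not of hydrogen, and the acetyl arene is electron-poor.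

**Step 8**
Reactants: 13 the acetyl dihydrobenzofuran
Product: 14 (1R)-1-[(2R,3S)-3-(tert-butyldimethylsilyloxy)-2-[3-(tert-butyldimethylsilyloxy)prop-1-en-2-yl]-2,3-dihydro-1-benzofuran-5-yl]ethan-1-ol
Conditions: (S)-2-methyl-CBS-oxazaborolidine (20 mol%), catecholborane (1.5 equiv), toluene, −78 °C
Reagents that add atoms: none
Why: Corey–Bakshi–Shibata reduction of an aryl methyl ketone with the (S)-oxazaborolidine (aryl as the large group) should give the (R)-carbinol under catalyst control, as for acetophenone, and catecholborane at −78 °C does not hydroborate the 1,1-disubstituted alkene.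

**Step 9**
Reactants: 14 the bis-silyl ether alcohol
Product: 15 (2R,3S)-5-[(1R)-1-hydroxyethyl]-2-(3-hydroxyprop-1-en-2-yl)-2,3-dihydro-1-benzofuran-3-ol
Conditions: TBAF (2.5 equiv), AcOH (2.5 equiv), THF, 0 °C to rt
Reagents that add atoms: none
Why: Fluoride cleavage of both TBS ethers, buffered with acetic acid so that the 3-hydroxy-2,3-dihydrobenzofuran meets neither strong base nor acid that could dehydrate it to the benzofuran.

**Step 10**
Reactants: 15 the triol
Product: 16 2-[(2R,3S)-3-hydroxy-5-[(1R)-1-hydroxyethyl]-2,3-dihydro-1-benzofuran-2-yl]prop-2-enal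
Conditions: TEMPO (10 mol%), PhI(OAc)2 (1.1 equiv), CH2Cl2, 0 °C to rt
Reagents that add atoms: none
Why: Oxoammonium (TEMPO/PhI(OAc)2) oxidation is selective for the unhindered primary allylic alcohol over the two secondary benzylic alcohols and stops at the aldehyde, giving the 2-substituted acrolein without touching a stereocentre.

**Step 11**
Reactants: 16 the enal diol; 17 tigloyl chloride [(2E)-2-methylbut-2-enoyl chloride]
Product: 18 (1R)-1-[(2R,3S)-3-{[(2E)-2-methylbut-2-enoyl]oxy}-2-(3-oxoprop-1-en-2-yl)-2,3-dihydro-1-benzofuran-5-yl]ethyl (2E)-2-methylbut-2-enoate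
Conditions: 17 (3 equiv), pyridine, DMAP (20 mol%), CH2Cl2, 0 °C to rt
Reagents that add atoms: none
Why: DMAP-catalysed acylation of both secondary benzylic hydroxyls proceeds with retention at the carbinol carbons, and pyridine as the only base avoids vinylketene formation, so the (E)-geometry of the tigloyl groups is kept.

**Compound list**
1 | D-ribono-1,4-lactone | O=C1O[C@H](CO)[C@@H](O)[C@H]1O | starting material
2 | 2,5-di-O-(tert-butyldimethylsilyl)-D-ribono-1,4-lactone | O=C1O[C@H](CO[Si](C)(C)C(C)(C)C)[C@@H](O)[C@H]1O[Si](C)(C)C(C)(C)C | intermediate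
3 | 2,5-di-O-(tert-butyldimethylsilyl)-3-O-(trimethylsilyl)-D-ribono-1,4-lactone | O=C1O[C@H](CO[Si](C)(C)C(C)(C)C)[C@@H](O[Si](C)(C)C)[C@H]1O[Si](C)(C)C(C)(C)C | intermediate
4 | trimethylsilylacetylene | C#C[Si](C)(C)C | starting material
5 | 2,5-di-O-(tert-butyldimethylsilyl)-3-O-(trimethylsilyl)-1-C-[(trimethylsilyl)ethynyl]-D-ribofuranose (anomer mixture) | C[Si](C)(C)C#CC1(O)O[C@H](CO[Si](C)(C)C(C)(C)C)[C@@H](O[Si](C)(C)C)[C@H]1O[Si](C)(C)C(C)(C)C | intermediate
6 | (4R,5S)-4,7-bis(tert-butyldimethylsilyloxy)-1-(trimethylsilyl)-5-(trimethylsilyloxy)hept-1-yne-3,6-dione | CC(C)(C)[Si](C)(C)OCC(=O)[C@@H](O[Si](C)(C)C)[C@@H](O[Si](C)(C)C(C)(C)C)C(=O)C#C[Si](C)(C)C | intermediate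
7 | (3R,4S)-4-(tert-butyldimethylsilyloxy)-2-[(tert-butyldimethylsilyloxy)methyl]-5-methylidene-7-(trimethylsilyl)-3-(trimethylsilyloxy)hept-1-en-6-yne | C=C(CO[Si](C)(C)C(C)(C)C)[C@@H](O[Si](C)(C)C)[C@@H](O[Si](C)(C)C(C)(C)C)C(=C)C#C[Si](C)(C)C | intermediate
8 | (3R,4S)-4-(tert-butyldimethylsilyloxy)-2-[(tert-butyldimethylsilyloxy)methyl]-5-methylidene-3-(trimethylsilyloxy)hept-1-en-6-yne | C=C(CO[Si](C)(C)C(C)(C)C)[C@@H](O[Si](C)(C)C)[C@@H](O[Si](C)(C)C(C)(C)C)C(=C)C#C | intermediate (not isolated)
9 | (3R,4S)-4-(tert-butyldimethylsilyloxy)-2-[(tert-butyldimethylsilyloxy)methyl]-5-methylidenehept-1-en-6-yn-3-ol | C=C(CO[Si](C)(C)C(C)(C)C)[C@H]([C@@H](O[Si](C)(C)C(C)(C)C)C(=C)C#C)O | intermediate (key-step precursor)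
10 | but-3-yn-2-one | CC(=O)C#C | starting material
11 | (2R,3S)-3-(tert-butyldimethylsilyloxy)-2-[3-(tert-butyldimethylsilyloxy)prop-1-en-2-yl]-4,5-dimethylideneoxolane | C=C(CO[Si](C)(C)C(C)(C)C)[C@H]1OC(=C)C(=C)[C@@H]1O[Si](C)(C)C(C)(C)C | intermediate (not isolated)
12 | 1-[(2R,3S)-3-(tert-butyldimethylsilyloxy)-2-[3-(tert-butyldimethylsilyloxy)prop-1-en-2-yl]-2,3,4,7-tetrahydro-1-benzofuran-5-yl]ethanone | C=C(CO[Si](C)(C)C(C)(C)C)[C@H]1OC2=C(CC(C(C)=O)=CC2)[C@@H]1O[Si](C)(C)C(C)(C)C | intermediate (not isolated)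
13 | 1-[(2R,3S)-3-(tert-butyldimethylsilyloxy)-2-[3-(tert-butyldimethylsilyloxy)prop-1-en-2-yl]-2,3-dihydro-1-benzofuran-5-yl]ethanone | C=C(CO[Si](C)(C)C(C)(C)C)[C@H]1Oc2ccc(C(C)=O)cc2[C@@H]1O[Si](C)(C)C(C)(C)C | intermediate (key-step product)
14 | (1R)-1-[(2R,3S)-3-(tert-butyldimethylsilyloxy)-2-[3-(tert-butyldimethylsilyloxy)prop-1-en-2-yl]-2,3-dihydro-1-benzofuran-5-yl]ethan-1-ol | C=C(CO[Si](C)(C)C(C)(C)C)[C@H]1Oc2ccc([C@@H](C)O)cc2[C@@H]1O[Si](C)(C)C(C)(C)C | intermediate
15 | (2R,3S)-5-[(1R)-1-hydroxyethyl]-2-(3-hydroxyprop-1-en-2-yl)-2,3-dihydro-1-benzofuran-3-ol | C=C(CO)[C@H]1Oc2ccc([C@@H](C)O)cc2[C@@H]1O | intermediate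
16 | 2-[(2R,3S)-3-hydroxy-5-[(1R)-1-hydroxyethyl]-2,3-dihydro-1-benzofuran-2-yl]prop-2-enal | C=C(C=O)[C@H]1Oc2ccc([C@@H](C)O)cc2[C@@H]1O | intermediate
17 | tigloyl chloride, (2E)-2-methylbut-2-enoyl chloride | C/C=C(\C)C(=O)Cl | starting material
18 | (1R)-1-[(2R,3S)-3-{[(2E)-2-methylbut-2-enoyl]oxy}-2-(3-oxoprop-1-en-2-yl)-2,3-dihydro-1-benzofuran-5-yl]ethyl (2E)-2-methylbut-2-enoate (CNP0292799.1) | C=C(C=O)[C@H]1Oc2ccc([C@@H](C)OC(=O)/C(C)=C/C)cc2[C@@H]1OC(=O)/C(C)=C/C | target

**Summary**
Total step count: 11. Longest linear sequence: 11 steps (1 to 18).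

**Steps most likely to fail**

Step 7 (proposed new method). The acid-sensitive dienyl ether 11 may be consumed (hydrolysis, oligomerisation, gold-mediated addition to the ynone) before the alkyne dienophile adds, or the cycloaddition may run with poor para-selectivity. The fallback uses known reaction types and sets out from 9. The gold-catalysed 5-exo-dig cycloisomerisation is run alone, the catalyst is removed by filtration through basic alumina, and the solution of 11 is heated with but-3-en-2-one (toluene, 60 °C), the alkene dienophile for which para-selective addition to 2-alkoxydienes is well established. This should give 1-[(2R,3S)-3-(tert-butyldimethylsilyloxy)-2-[3-(tert-butyldimethylsilyloxy)prop-1-en-2-yl]-2,3,4,5,6,7-hexahydro-1-benzofuran-5-yl]ethanone F1 as C5 epimers. Twofold dehydrogenation with DDQ (2.3 equiv, 1,4-dioxane, 80 °C) then returns to the route at 13.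

Step 5. The basic ylide may enolise the 1,4-diketone, in which each carbonyl acidifies a C–H that has a silyloxy group β to it, leading to β-elimination or epimerisation of the two carbinol centres. The fallback has only one ketone present at a time and sets out from 3. Me(MeO)NH·HCl/Me3Al (CH2Cl2, 0 °C) opens the lactone to N-methoxy-N-methyl-2,5-di-O-(tert-butyldimethylsilyl)-3-O-(trimethylsilyl)-D-ribonamide F2. Dess–Martin oxidation gives (2R,3S)-2,5-bis(tert-butyldimethylsilyloxy)-N-methoxy-N-methyl-4-oxo-3-(trimethylsilyloxy)pentanamide F3. Wittig methylenation, to which the amide is inert, gives (2R,3R)-2-(tert-butyldimethylsilyloxy)-4-[(tert-butyldimethylsilyloxy)methyl]-N-methoxy-N-methyl-3-(trimethylsilyloxy)pent-4-enamide F4. Lithium (trimethylsilyl)acetylide converts the amide into (4R,5R)-4-(tert-butyldimethylsilyloxy)-6-[(tert-butyldimethylsilyloxy)methyl]-1-(trimethylsilyl)-5-(trimethylsilyloxy)hept-6-en-1-yn-3-one F5, and a second Wittig methylenation returns to the route at 7.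

Step 1. Silylation may discriminate poorly between O2 and O3, or the silyl group may migrate between them. The fallback fixes the regiochemistry by ring constraints and sets out from 1. PhCHO/conc. HCl gives the known 3,4-O-[(R)-benzylidene]-D-ribono-1,5-lactone F6, in which only O2 is free. TBSCl/imidazole gives 2-O-(tert-butyldimethylsilyl)-3,4-O-[(R)-benzylidene]-D-ribono-1,5-lactone F7. Hydrogenolysis (H2, Pd/C, EtOAc) removes the acetal and the diol relactonises to 2-O-(tert-butyldimethylsilyl)-D-ribono-1,4-lactone F8. TBSCl (1.05 equiv)/imidazole then silylates only the primary hydroxyl and returns to the route at 2.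

**Further compounds**
F1 | step 7 | 1-[(2R,3S)-3-(tert-butyldimethylsilyloxy)-2-[3-(tert-butyldimethylsilyloxy)prop-1-en-2-yl]-2,3,4,5,6,7-hexahydro-1-benzofuran-5-yl]ethanone (C5 epimers) | C=C(CO[Si](C)(C)C(C)(C)C)[C@H]1OC2=C(CC(C(C)=O)CC2)[C@@H]1O[Si](C)(C)C(C)(C)C
F2 | step 5 | N-methoxy-N-methyl-2,5-di-O-(tert-butyldimethylsilyl)-3-O-(trimethylsilyl)-D-ribonamide | CON(C)C(=O)[C@H](O[Si](C)(C)C(C)(C)C)[C@H](O[Si](C)(C)C)[C@H](O)CO[Si](C)(C)C(C)(C)C
F3 | step 5 | (2R,3S)-2,5-bis(tert-butyldimethylsilyloxy)-N-methoxy-N-methyl-4-oxo-3-(trimethylsilyloxy)pentanamide | CON(C)C(=O)[C@H](O[Si](C)(C)C(C)(C)C)[C@H](O[Si](C)(C)C)C(=O)CO[Si](C)(C)C(C)(C)C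
F4 | step 5 | (2R,3R)-2-(tert-butyldimethylsilyloxy)-4-[(tert-butyldimethylsilyloxy)methyl]-N-methoxy-N-methyl-3-(trimethylsilyloxy)pent-4-enamide | CON(C)C(=O)[C@H](O[Si](C)(C)C(C)(C)C)[C@H](O[Si](C)(C)C)C(=C)CO[Si](C)(C)C(C)(C)C
F5 | step 5 | (4R,5R)-4-(tert-butyldimethylsilyloxy)-6-[(tert-butyldimethylsilyloxy)methyl]-1-(trimethylsilyl)-5-(trimethylsilyloxy)hept-6-en-1-yn-3-one | C[Si](C)(C)C#CC(=O)[C@H](O[Si](C)(C)C(C)(C)C)[C@H](O[Si](C)(C)C)C(=C)CO[Si](C)(C)C(C)(C)C
F6 | step 1 | 3,4-O-[(R)-benzylidene]-D-ribono-1,5-lactone | O=C1OC[C@H]2O[C@@H](c3ccccc3)O[C@H]2[C@H]1O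
F7 | step 1 | 2-O-(tert-butyldimethylsilyl)-3,4-O-[(R)-benzylidene]-D-ribono-1,5-lactone | O=C1OC[C@H]2O[C@@H](c3ccccc3)O[C@H]2[C@H]1O[Si](C)(C)C(C)(C)C
F8 | step 1 | 2-O-(tert-butyldimethylsilyl)-D-ribono-1,4-lactone | O=C1O[C@H](CO)[C@@H](O)[C@H]1O[Si](C)(C)C(C)(C)C
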